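The route rests on building, not buying, the benzene ring of the 7-hydroxy-5-(2-oxopropyl)chromone half. Its atoms C4a, C5, C6, C7, C8 and C8a carry an intact polyketide pattern (the C4 carbonyl on C4a, oxygen on C7 and C8a, a carbon chain on C5), so the C4a–C5 bond is cut as an aldol bond. In one operation a mild amine converts an open-chain diketo-dioxinone, whose third ketone is masked as a dioxolane, into the fully substituted resorcylate acetonide. Its lactone carbon becomes C4: reduction to the salicylaldehyde, union with a 5-propargyl-8-methoxychromone from isovanillin, oxidation to the ynone and oxa-Michael closure complete the second pyranone.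

Key step: step 9

Remark on the chemistry: the target has no stereocentre, stereoaxis or configurable double bond. It is achiral, so the request for a single enantiomer needs no measure. The carbinol and lactol centres that arise in three intermediates are racemic and are erased within the route.

Step 1
Reactants: 1 isovanillin (3-hydroxy-4-methoxybenzaldehyde)
Product: 2 3-hydroxy-2-iodo-4-methoxybenzaldehyde
Conditions: ICl, pyridine, 1,4-dioxane, 0 °C → rt
Reagents that add atoms: iodine monochloride, ClI
Why: Electrophilic aromatic iodination, in which the free phenol directs the pyridine-moderated I+ to its only open ortho position, C-2 between OH and CHO, the established site for this reagent on isovanillin.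

Step 2
Reactants: 2 3-hydroxy-2-iodo-4-methoxybenzaldehyde
Product: 3 3-(dimethoxymethyl)-2-iodo-6-methoxyphenol
Conditions: HC(OMe)3, TsOH (cat.), MeOH, rt; Et3N quench
Reagents that add atoms: trimethyl orthoformate, COC(OC)OC
Why: Acid-catalysed acetalisation with the orthoformate as water scavenger; the mask keeps the formyl group away from the secondary amine of step 3 and from the nucleophilic α-carbon of the amine adduct formed next to it, which could otherwise close a five-membered aldol ring.

Step 3
Reactants: 3 3-(dimethoxymethyl)-2-iodo-6-methoxyphenol; 4 3-methylbut-1-yne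
Product: 8 2-isopropyl-8-methoxy-4-oxo-4H-chromene-5-carbaldehyde, via ynone acetal 5 (not isolated), via enaminone acetal 6 (not isolated), via chromone acetal 7 (not isolated)
Conditions: CO (10 bar), PdCl2(dppf) (3 mol %), 4 (3 equiv), Et2NH, autoclave, 70 °C; then EtOAc / 1 M aq HCl, rt
Reagents that add atoms: carbon monoxide, [C-]#[O+]; water, O
Why: Carbonylative Sonogashira annulation of an o-iodophenol: oxidative addition, CO insertion and alkynylation should give 5, diethylamine adds to the triple bond to give 6, the phenol displaces the amine at the β-carbon (net 6-endo closure, no aurone) to give 7, and the acidic wash unmasks the aldehyde; copper is left out to hold back the direct coupling that leads to a benzofuran.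

Step 4
Reactants: 8 2-isopropyl-8-methoxy-4-oxo-4H-chromene-5-carbaldehyde
Product: 10 2-(2-isopropyl-8-methoxy-4-oxo-4H-chromen-5-yl)acetaldehyde, via enol ether 9 (not isolated)
Conditions: MeOCH2PPh3Cl, KOtBu, THF, 0 °C; 8, −78 → 0 °C; then 3 M aq HCl, 40 °C; used crude
Reagents that add atoms: (methoxymethyl)triphenylphosphonium chloride, COC[P+](c1ccccc1)(c1ccccc1)c1ccccc1.[Cl-]; water, O
Why: Wittig methoxymethylenation occurs at the aldehyde, far more electrophilic than the vinylogous-ester carbonyl C-4, and the E/Z enol ether mixture converges on one arylacetaldehyde when the same flask is acidified, the acid being kept moderate so that the new aldehyde does not condense with nucleophilic C-3.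

Step 5
Reactants: 10 2-(2-isopropyl-8-methoxy-4-oxo-4H-chromen-5-yl)acetaldehyde
Product: 11 2-isopropyl-8-methoxy-5-(prop-2-yn-1-yl)-4H-chromen-4-one
Conditions: dimethyl (1-diazo-2-oxopropyl)phosphonate, K2CO3, MeOH, 0 °C → rt
Reagents that add atoms: dimethyl (1-diazo-2-oxopropyl)phosphonate, COP(=O)(OC)C(=[N+]=[N-])C(C)=O
Why: Seyferth–Gilbert homologation in the Ohira–Bestmann form: methanolysis frees the diazomethylphosphonate anion, which olefinates the aldehyde, and loss of N2 with a 1,2-hydride shift should give the terminal alkyne under carbonate conditions too mild to move the triple bond to the allene if the reaction is stopped at full conversion.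

Step 6
Reactants: 12 2,2,6-trimethyl-4H-1,3-dioxin-4-one
Product: 13 2,2-dimethyl-6-(2-oxopropyl)-4H-1,3-dioxin-4-one
Conditions: 12 (2 equiv), LiHMDS (2 equiv), THF, −78 °C; AcCl (1 equiv), −78 °C; 1 M aq HCl
Reagents that add atoms: acetyl chloride, CC(=O)Cl
Why: Vinylogous Claisen acylation, in which the lithium dienolate formed at the 6-methyl group is C-acetylated at its γ-terminus and the second equivalent of dienolate takes up the more acidic proton of the product.

Step 7
Reactants: 14 ethyl 2-(2-methyl-1,3-dioxolan-2-yl)acetate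
Product: 15 N-methoxy-N-methyl-2-(2-methyl-1,3-dioxolan-2-yl)acetamide
Conditions: MeNH(OMe)·HCl, iPrMgCl, THF, −20 → 0 °C
Reagents that add atoms: N,O-dimethylhydroxylamine hydrochloride, CNOC.Cl
Why: Ester aminolysis by the magnesium amide of N,O-dimethylhydroxylamine (Weinreb amide synthesis), run cold so that the α-methylene is not enolised and the β-ketal stays closed.

Step 8
Reactants: 13 2,2-dimethyl-6-(2-oxopropyl)-4H-1,3-dioxin-4-one; 15 N-methoxy-N-methyl-2-(2-methyl-1,3-dioxolan-2-yl)acetamide
Product: 16 2,2-dimethyl-6-[5-(2-methyl-1,3-dioxolan-2-yl)-2,4-dioxopentyl]-4H-1,3-dioxin-4-one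
Conditions: 13, LDA (2.2 equiv), THF, −78 °C; 15, −78 → −40 °C; AcOH, then pH 7 buffer
Reagents that add atoms: none
Why: Claisen-type acylation of a dianion: the last-formed and most reactive carbanion, at the terminal methyl, attacks the Weinreb amide, whose chelated tetrahedral adduct lasts until the quench and so blocks over-addition and proton loss from the product, while the weakly acidic quench spares the dioxolane.

Step 9
Reactants: 16 2,2-dimethyl-6-[5-(2-methyl-1,3-dioxolan-2-yl)-2,4-dioxopentyl]-4H-1,3-dioxin-4-one
Product: 18 7-hydroxy-2,2-dimethyl-5-[(2-methyl-1,3-dioxolan-2-yl)methyl]-4H-1,3-benzodioxin-4-one, via cyclic aldol 17 (not isolated)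
Conditions: Et3N, CH2Cl2, rt
Reagents that add atoms: none
Why: Triethylamine removes a proton from the methylene between dioxinone C-6 and the first chain ketone; the cross-conjugated dienolate attacks through dioxinone C-5 (future C4a) the second chain ketone (future C5) to give aldol 17, which loses water by E1cB and tautomerises to the phenol, so aromatisation drives the sequence to completion. The closest known reaction type is the amine- or carbonate-mediated cycloaromatisation of 6-(2,4-dioxoalkyl)-1,3-dioxin-4-ones to acetonide-protected β-resorcylates, of which 16 is an ordinary member with a new terminal group. The single ring closed is the carbocycle, in a 6-(enolexo)-exo-trig mode, because the reacting enolate bond C4=C5 of the dioxinone lies outside the new ring and the attacked C=O is exocyclic to it. No stereocentre remains: the carbinol carbon of 17 forms as a racemate and becomes sp2 on dehydration. The selectivity needed is regioselectivity among the aldol folds, and the substrate secures it because only C-5 and the second ketone are spaced for a six-membered ring, the dioxinone carbonyl is a poorly electrophilic vinylogous carbonate, and the third ketone is locked as the dioxolane and can act neither as acceptor nor as enol donor. The weak base at room temperature should leave the ketal closed, because the 1,3-diketone is held as its enolate and the methylene next to the ketal is not deprotonated.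

Step 10
Reactants: 18 7-hydroxy-2,2-dimethyl-5-[(2-methyl-1,3-dioxolan-2-yl)methyl]-4H-1,3-benzodioxin-4-one
Product: 19 7-(methoxymethoxy)-2,2-dimethyl-5-[(2-methyl-1,3-dioxolan-2-yl)methyl]-4H-1,3-benzodioxin-4-one
Conditions: MOMCl, iPr2NEt, CH2Cl2, 0 °C → rt
Reagents that add atoms: chloromethyl methyl ether, COCCl
Why: O-alkylation of the only free phenol; the MOM ether removes the acidic proton and the para phenoxide donation that would deactivate the carbonyl carbon in steps 11 and 12, and it falls together with the dioxolane in step 15.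

Step 11
Reactants: 19 7-(methoxymethoxy)-2,2-dimethyl-5-[(2-methyl-1,3-dioxolan-2-yl)methyl]-4H-1,3-benzodioxin-4-one
Product: 21 2-hydroxy-4-(methoxymethoxy)-6-[(2-methyl-1,3-dioxolan-2-yl)methyl]benzaldehyde, via lactol 20 (not isolated)
Conditions: DIBAL-H (1.2 equiv), CH2Cl2, −78 °C; MeOH, aq Rochelle salt
Reagents that add atoms: none
Why: Partial reduction of a lactone: one hydride gives the aluminium salt of lactol 20, which persists at −78 °C and on aqueous work-up collapses with loss of acetone to the hydrogen-bonded salicylaldehyde, a known passage from benzodioxinones to salicylaldehydes that leaves acetals untouched.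

Step 12
Reactants: 11 2-isopropyl-8-methoxy-5-(prop-2-yn-1-yl)-4H-chromen-4-one; 21 2-hydroxy-4-(methoxymethoxy)-6-[(2-methyl-1,3-dioxolan-2-yl)methyl]benzaldehyde
Product: 22 5-{4-hydroxy-4-[2-hydroxy-4-(methoxymethoxy)-6-[(2-methyl-1,3-dioxolan-2-yl)methyl]phenyl]but-2-yn-1-yl}-2-isopropyl-8-methoxy-4H-chromen-4-one (racemic)
Conditions: 11 (1.1 equiv), LiHMDS (1.1 equiv), THF, −78 °C; added to 21 + LiHMDS (1.0 equiv), THF, −78 °C; → −20 °C; AcOH; used crude
Reagents that add atoms: none
Why: Acetylide 1,2-addition to an aldehyde: the non-nucleophilic amide removes the kinetically most acidic proton (terminal C–H), the phenol is turned into its lithium salt beforehand so that no acetylide is lost, the aldehyde is by far the best electrophile present, no acidic ynone or acetone ever meets the acetylide, and the carbinol centre forms as a racemate that step 13 erases.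

Step 13
Reactants: 22 the racemic propargylic alcohol of step 12
Product: 23 5-{4-[2-hydroxy-4-(methoxymethoxy)-6-[(2-methyl-1,3-dioxolan-2-yl)methyl]phenyl]-4-oxobut-2-yn-1-yl}-2-isopropyl-8-methoxy-4H-chromen-4-one
Conditions: activated MnO2 (excess), CH2Cl2, rt
Reagents that add atoms: none
Why: Heterogeneous MnO2 oxidation is selective for the doubly activated (benzylic and propargylic) carbinol, needs neither acid nor base, and should leave the phenol, both acetals and the skipped methylene alone, while the stereocentre disappears.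

Step 14
Reactants: 23 the o-hydroxyaryl ynone of step 13
Product: 25 2-[(2-isopropyl-8-methoxy-4-oxo-4H-chromen-5-yl)methyl]-7-(methoxymethoxy)-5-[(2-methyl-1,3-dioxolan-2-yl)methyl]-4H-chromen-4-one, via enaminone 24 (not isolated)
Conditions: Et2NH, EtOH, rt → 50 °C
Reagents that add atoms: none
Why: Amine-mediated 6-endo-dig oxa-Michael closure of an o-hydroxyaryl ynone: diethylamine adds to the β-carbon to give 24 and the phenol displaces it by addition–elimination, so the five-membered aurone mode is shut out and any allenone formed by proton shift funnels into the same chromone.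

Step 15
Reactants: 25 the protected bischromone of step 14
Product: 26 CNP0592286.0, 7-hydroxy-2-[(2-isopropyl-8-methoxy-4-oxo-4H-chromen-5-yl)methyl]-5-(2-oxopropyl)-4H-chromen-4-one
Conditions: 2 M aq HCl, THF, 45 °C
Reagents that add atoms: water, O
Why: Acid-catalysed hydrolysis removes both acetal-type groups (dioxolane and MOM) in one operation; both chromones, the aryl methyl ether and the acetonyl ketone tolerate dilute acid, and isolating 25 first keeps diethylamine away from the liberated formaldehyde so that no Mannich reaction can start.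

Compound list
1 | isovanillin (3-hydroxy-4-methoxybenzaldehyde) | COc1ccc(C=O)cc1O | starting material
2 | 3-hydroxy-2-iodo-4-methoxybenzaldehyde | COc1ccc(C=O)c(I)c1O | intermediate
3 | 3-(dimethoxymethyl)-2-iodo-6-methoxyphenol | COc1ccc(C(OC)OC)c(I)c1O | intermediate
4 | 3-methylbut-1-yne | CC(C)C#C | starting material
5 | 1-[6-(dimethoxymethyl)-2-hydroxy-3-methoxyphenyl]-4-methylpent-2-yn-1-one | COc1ccc(C(OC)OC)c(C(=O)C#CC(C)C)c1O | intermediate (not isolated)
6 | 3-(diethylamino)-1-[6-(dimethoxymethyl)-2-hydroxy-3-methoxyphenyl]-4-methylpent-2-en-1-one (alkene geometry not defined) | COc1ccc(C(OC)OC)c(C(=O)C=C(N(CC)CC)C(C)C)c1O | intermediate (not isolated)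
7 | 5-(dimethoxymethyl)-2-isopropyl-8-methoxy-4H-chromen-4-one | COc1ccc(C(OC)OC)c2c(=O)cc(C(C)C)oc12 | intermediate (not isolated)
8 | 2-isopropyl-8-methoxy-4-oxo-4H-chromene-5-carbaldehyde | COc1ccc(C=O)c2c(=O)cc(C(C)C)oc12 | intermediate
9 | 2-isopropyl-8-methoxy-5-(2-methoxyethenyl)-4H-chromen-4-one (E/Z mixture) | COC=Cc1ccc(OC)c2oc(C(C)C)cc(=O)c12 | intermediate (not isolated)
10 | 2-(2-isopropyl-8-methoxy-4-oxo-4H-chromen-5-yl)acetaldehyde | O=CCc1ccc(OC)c2oc(C(C)C)cc(=O)c12 | intermediate
11 | 2-isopropyl-8-methoxy-5-(prop-2-yn-1-yl)-4H-chromen-4-one | C#CCc1ccc(OC)c2oc(C(C)C)cc(=O)c12 | intermediate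
12 | 2,2,6-trimethyl-4H-1,3-dioxin-4-one | CC1=CC(=O)OC(C)(C)O1 | starting material
13 | 2,2-dimethyl-6-(2-oxopropyl)-4H-1,3-dioxin-4-one | CC(=O)CC1=CC(=O)OC(C)(C)O1 | intermediate
14 | ethyl 2-(2-methyl-1,3-dioxolan-2-yl)acetate | CCOC(=O)CC1(C)OCCO1 | starting material
15 | N-methoxy-N-methyl-2-(2-methyl-1,3-dioxolan-2-yl)acetamide | CON(C)C(=O)CC1(C)OCCO1 | intermediate
16 | 2,2-dimethyl-6-[5-(2-methyl-1,3-dioxolan-2-yl)-2,4-dioxopentyl]-4H-1,3-dioxin-4-one | CC1(CC(=O)CC(=O)CC2=CC(=O)OC(C)(C)O2)OCCO1 | intermediate
17 | 5-hydroxy-2,2-dimethyl-5-[(2-methyl-1,3-dioxolan-2-yl)methyl]-5,6-dihydro-4H-1,3-benzodioxine-4,7(8H)-dione (racemic, drawn as the conjugated dioxinone tautomer) | CC1(C)OC(=O)C2=C(CC(=O)CC2(O)CC3(C)OCCO3)O1 | intermediate (not isolated)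
18 | 7-hydroxy-2,2-dimethyl-5-[(2-methyl-1,3-dioxolan-2-yl)methyl]-4H-1,3-benzodioxin-4-one | CC1(C)OC(=O)c2c(CC3(C)OCCO3)cc(O)cc2O1 | intermediate
19 | 7-(methoxymethoxy)-2,2-dimethyl-5-[(2-methyl-1,3-dioxolan-2-yl)methyl]-4H-1,3-benzodioxin-4-one | COCOc1cc(CC2(C)OCCO2)c2c(c1)OC(C)(C)OC2=O | intermediate
20 | 7-(methoxymethoxy)-2,2-dimethyl-5-[(2-methyl-1,3-dioxolan-2-yl)methyl]-4H-1,3-benzodioxin-4-ol (racemic lactol) | COCOc1cc(CC2(C)OCCO2)c2c(c1)OC(C)(C)OC2O | intermediate (not isolated)
21 | 2-hydroxy-4-(methoxymethoxy)-6-[(2-methyl-1,3-dioxolan-2-yl)methyl]benzaldehyde | COCOc1cc(O)c(C=O)c(CC2(C)OCCO2)c1 | intermediate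
22 | 5-{4-hydroxy-4-[2-hydroxy-4-(methoxymethoxy)-6-[(2-methyl-1,3-dioxolan-2-yl)methyl]phenyl]but-2-yn-1-yl}-2-isopropyl-8-methoxy-4H-chromen-4-one (racemic) | COCOc1cc(O)c(C(O)C#CCc2ccc(OC)c3oc(C(C)C)cc(=O)c23)c(CC4(C)OCCO4)c1 | intermediate
23 | 5-{4-[2-hydroxy-4-(methoxymethoxy)-6-[(2-methyl-1,3-dioxolan-2-yl)methyl]phenyl]-4-oxobut-2-yn-1-yl}-2-isopropyl-8-methoxy-4H-chromen-4-one | COCOc1cc(O)c(C(=O)C#CCc2ccc(OC)c3oc(C(C)C)cc(=O)c23)c(CC4(C)OCCO4)c1 | intermediate
24 | 5-{2-(diethylamino)-4-[2-hydroxy-4-(methoxymethoxy)-6-[(2-methyl-1,3-dioxolan-2-yl)methyl]phenyl]-4-oxobut-2-en-1-yl}-2-isopropyl-8-methoxy-4H-chromen-4-one (alkene geometry not defined) | COCOc1cc(O)c(C(=O)C=C(Cc2ccc(OC)c3oc(C(C)C)cc(=O)c23)N(CC)CC)c(CC4(C)OCCO4)c1 | intermediate (not isolated)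
25 | 2-[(2-isopropyl-8-methoxy-4-oxo-4H-chromen-5-yl)methyl]-7-(methoxymethoxy)-5-[(2-methyl-1,3-dioxolan-2-yl)methyl]-4H-chromen-4-one | COCOc1cc(CC2(C)OCCO2)c2c(=O)cc(Cc3ccc(OC)c4oc(C(C)C)cc(=O)c34)oc2c1 | intermediate
26 | CNP0592286.0, 7-hydroxy-2-[(2-isopropyl-8-methoxy-4-oxo-4H-chromen-5-yl)methyl]-5-(2-oxopropyl)-4H-chromen-4-one (achiral) | COc1ccc(Cc2cc(=O)c3c(CC(C)=O)cc(O)cc3o2)c2c(=O)cc(C(C)C)oc12 | target

Total step count: 15.
Longest linear sequence: 9 steps. Both branches have this length: steps 1–5 then 12–15, and steps 6, 8–11 then 12–15.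

Steps most likely to fail

Step 12 (fragment union).
- What may go wrong: the amide base or the acetylide may act on the chromone of the alkyne partner faster than the acetylide adds to the electron-rich, phenoxide-deactivated aldehyde. The competing processes are deprotonation at the isopropyl methine, propargyl-to-allenyl proton shift, and addition at C-4.
- Fallback: the fallback makes the alkynyl-metal by reduction instead of deprotonation (Nozaki–Hiyama–Kishi coupling) and sets out from 11 and 21. Compound 11 is converted with NIS and catalytic AgNO3 in acetone into the 1-iodoalkyne 5-(3-iodoprop-2-yn-1-yl)-2-isopropyl-8-methoxy-4H-chromen-4-one F1. Compound 21 is silylated (TBSCl, imidazole, DMF) to 2-(tert-butyldimethylsilyloxy)-4-(methoxymethoxy)-6-[(2-methyl-1,3-dioxolan-2-yl)methyl]benzaldehyde F2, which is no longer a deactivated phenoxide. CrCl2 with catalytic NiCl2 in THF–DMF should join the two under neutral conditions to the silylated propargylic alcohol F3. TBAF buffered with AcOH removes the silyl group, wherever it sits after a possible O-to-O shift, and the route is rejoined at 22.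

Step 3 (carbonylative annulation).
- What may go wrong: oxidative addition and CO insertion at the doubly ortho-substituted iodide may be slow. Direct alkynylation with benzofuran closure, or capture of the acylpalladium by diethylamine, could then take over.
- Fallback: the fallback delivers the carbonyl carbon inside an acyl donor instead of as CO gas and sets out from 3 and 4. Alkyne 4 is lithiated (n-BuLi, THF, −78 °C) and treated with N-methoxy-N-methylcarbamoyl chloride to give N-methoxy-N,4-dimethylpent-2-ynamide F4. Phenol 3 is converted into its magnesium salt (MeMgCl, LiCl) and then undergoes iodine–magnesium exchange (iPrMgCl, −20 °C). The aryl Grignard reagent is acylated by F4, which brings the route back at 5, isolated this time. Treatment with diethylamine and then the acidic wash, as in step 3, leads on to 8.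

Step 8 (dianion acylation).
- What may go wrong: proton transfer from the α-methylene of the amide to the dianion, followed by β-elimination that opens the dioxolane, may outrun C-acylation.
- Fallback: the fallback replaces the Claisen acylation by an aldol addition followed by oxidation and sets out from 14 and 13. Ester 14 is reduced (DIBAL-H, CH2Cl2, −78 °C) to 2-(2-methyl-1,3-dioxolan-2-yl)acetaldehyde F5. The dianion of 13 (LDA, THF, −78 °C) adds to this far more reactive carbonyl to give the racemic β-hydroxy ketone 6-[4-hydroxy-5-(2-methyl-1,3-dioxolan-2-yl)-2-oxopentyl]-2,2-dimethyl-4H-1,3-dioxin-4-one F6. Dess–Martin periodinane buffered with NaHCO3 oxidises it to the diketone, rejoining the route at 16.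

Further compounds
F1 | step 12 | 5-(3-iodoprop-2-yn-1-yl)-2-isopropyl-8-methoxy-4H-chromen-4-one | COc1ccc(CC#CI)c2c(=O)cc(C(C)C)oc12
F2 | step 12 | 2-(tert-butyldimethylsilyloxy)-4-(methoxymethoxy)-6-[(2-methyl-1,3-dioxolan-2-yl)methyl]benzaldehyde | COCOc1cc(O[Si](C)(C)C(C)(C)C)c(C=O)c(CC2(C)OCCO2)c1
F3 | step 12 | 5-{4-[2-(tert-butyldimethylsilyloxy)-4-(methoxymethoxy)-6-[(2-methyl-1,3-dioxolan-2-yl)methyl]phenyl]-4-hydroxybut-2-yn-1-yl}-2-isopropyl-8-methoxy-4H-chromen-4-one (racemic) | COCOc1cc(O[Si](C)(C)C(C)(C)C)c(C(O)C#CCc2ccc(OC)c3oc(C(C)C)cc(=O)c23)c(CC4(C)OCCO4)c1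
F4 | step 3 | N-methoxy-N,4-dimethylpent-2-ynamide | CON(C)C(=O)C#CC(C)C
F5 | step 8 | 2-(2-methyl-1,3-dioxolan-2-yl)acetaldehyde | CC1(CC=O)OCCO1
F6 | step 8 | 6-[4-hydroxy-5-(2-methyl-1,3-dioxolan-2-yl)-2-oxopentyl]-2,2-dimethyl-4H-1,3-dioxin-4-one (racemic) | CC1(CC(O)CC(=O)CC2=CC(=O)OC(C)(C)O2)OCCO1
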